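**Plan**

- Halimane numbering is used: ring A = C1–C5 and C10, ring B = C5–C10, ester on C4, C17 on C8, C20 on C9, side chain C11–C16. The α face carries H-5 and the methyl groups on C4, C8 and C9; the β face carries the ester and C11.
- Retrosynthesis, in order: the C15 formate and the silyl groups; H-5 and the C1=C10 alkene back to a C1 allylic alcohol with a C5=C10 alkene; the C17 methyl back to a formyl group; ring B cut at C6–C7 and C8–C9 into acrolein and the ring-A diene C6=C5–C10=C9; the diene cut at C5–C10 and C9–C11 into a vinyl triflate, an alkyne and a side-chain borane; then C1–C10 (alkynylation) and C3–C4 (Michael addition).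
- Forward: the acyclic C4–C1 chain is built first, ring A and the side chain are joined in one palladium cascade, ring B follows by [4+2] cycloaddition, then the alkene is moved and the formate is set.
- Enabling feature: ring B shares the C5–C10 edge with ring A and both fusion carbons can be trigonal; C1 next to C10 can carry a sacrificial oxygen; the cis C17/C20 methyls on C8/C9 map onto an endo formyl group and the outside methyl of a geometrically defined diene terminus.
- Stereochemistry: C4 from a catalytic asymmetric Michael addition; C1 from a catalytic asymmetric alkynylation; C8 and C9 from the cycloaddition (endo rule, alkene geometry from syn-carbopalladation, attack anti to the C1 silyloxy group); C5 from C1 by suprafacial hydrogen transfer in an allylic diazene; 13E from the starting enynol.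

Key step: step 8

Remark: the catalyst and ligand antipodes in steps 1 and 2 are those that give 2S and 5R (alkynyl group to the aldehyde Si face); the sense is not asserted from memory. Commercial (E)-3-methylpent-2-en-4-yn-1-ol is taken as the pure E isomer.

**Route**

Step 1
Reactants: 1 methyl 2-methyl-3-oxobutanoate; 2 acrolein
Product: 3 methyl (2S)-2-acetyl-2-methyl-5-oxopentanoate
Conditions: 9-O-(9-phenanthryl)-6'-hydroxy cinchona alkaloid (cupreidine or cupreine type, 10 mol %), acrolein (3 equiv), CH2Cl2, −24 °C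
Reagents that add atoms: none
Why: Enantioselective organocatalytic Michael addition of an α-substituted β-keto ester to acrolein, in which the bifunctional catalyst (quinuclidine base, phenol hydrogen-bond donor) fixes the enolate face and so sets the quaternary C4.

Step 2
Reactants: 3 methyl (2S)-2-acetyl-2-methyl-5-oxopentanoate; 4 propyne
Product: 5 methyl (2S,5R)-2-acetyl-5-hydroxy-2-methyloct-6-ynoate
Conditions: propyne (3 equiv), ZnMe2 (3 equiv), ProPhenol ligand (20 mol %), Ph3P=O (40 mol %), toluene, 0 °C; aq NH4Cl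
Reagents that add atoms: none
Why: Catalytic asymmetric addition of an alkynylzinc to an aldehyde, which should take the aldehyde in preference to the hindered ketone and the ester and set C1 (R) by reagent control.

Step 3
Reactants: 5 methyl (2S,5R)-2-acetyl-5-hydroxy-2-methyloct-6-ynoate
Product: 6 methyl (2S,5R)-2-acetyl-2-methyl-5-[(triethylsilyl)oxy]oct-6-ynoate
Conditions: Et3SiCl, imidazole, CH2Cl2, 0 °C
Reagents that add atoms: chlorotriethylsilane, CC[Si](Cl)(CC)CC
Why: Silylation of the secondary alcohol masks it for the enolisation and the Lewis acid step and installs the group that later shields the β face; no stereocentre is touched.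

Step 4
Reactants: 6 methyl (2S,5R)-2-acetyl-2-methyl-5-[(triethylsilyl)oxy]oct-6-ynoate
Product: 7 methyl (2S,5R)-2-methyl-5-[(triethylsilyl)oxy]-2-{1-[(trifluoromethanesulfonyl)oxy]ethenyl}oct-6-ynoate
Conditions: KN(SiMe3)2, THF, −78 °C; PhNTf2, −78 to 0 °C
Reagents that add atoms: N-phenylbis(trifluoromethanesulfonimide), O=S(=O)(N(c1ccccc1)S(=O)(=O)C(F)(F)F)C(F)(F)F
Why: Enol triflate formation, regiospecific because C4 is quaternary and the ketone can enolise only toward the C6 methyl group.

Step 5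
Reactants: 8 (2E)-3-methylpent-2-en-4-yn-1-ol
Product: 9 tert-butyl{[(2E)-3-methylpent-2-en-4-yn-1-yl]oxy}diphenylsilane
Conditions: t-BuPh2SiCl, imidazole, CH2Cl2, 23 °C
Reagents that add atoms: tert-butyl(chloro)diphenylsilane, CC(C)(C)[Si](Cl)(c1ccccc1)c1ccccc1
Why: Silylation of the primary allylic alcohol gives an ether that should survive every later step up to the fluoride cleavage and cannot ionise at C15.

Step 6
Reactants: 9 tert-butyl{[(2E)-3-methylpent-2-en-4-yn-1-yl]oxy}diphenylsilane
Product: 10 tert-butyl{[(2E)-3-methylpenta-2,4-dien-1-yl]oxy}diphenylsilane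
Conditions: H2 (1 atm), Pd/CaCO3 poisoned with Pb(OAc)2, quinoline, hexane/EtOAc, 23 °C
Reagents that add atoms: none
Why: Semihydrogenation of the terminal alkyne over poisoned palladium gives the vinyl group and leaves the trisubstituted E alkene, which becomes the 13E alkene, unchanged.

Step 7
Reactants: 7 methyl (2S,5R)-2-methyl-5-[(triethylsilyl)oxy]-2-{1-[(trifluoromethanesulfonyl)oxy]ethenyl}oct-6-ynoate; 10 tert-butyl{[(2E)-3-methylpenta-2,4-dien-1-yl]oxy}diphenylsilane
Product: 12 methyl (1S,3E,4R)-3-[(5E)-7-{[tert-butyl(diphenyl)silyl]oxy}-5-methylhept-5-en-2-ylidene]-1-methyl-2-methylidene-4-[(triethylsilyl)oxy]cyclohexane-1-carboxylate (C11 cis to C5; C20 cis to C1), via alkyl-9-BBN borane 11 (not isolated)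
Conditions: 10, 9-borabicyclo[3.3.1]nonane (1.2 equiv), THF, 0 to 23 °C; then 7, PdCl2(dppf) (5 mol %), K3PO4 (3 equiv, aq), THF/DMF, 50 °C
Reagents that add atoms: none
Why: Carbopalladation/B-alkyl Suzuki–Miyaura cascade in which zerovalent palladium inserts into the vinyl triflate, a 6-exo-dig syn insertion of the alkyne closes ring A (C5–C10), and the dienylpalladium couples with borane 11 with retention (C9–C11), so that C11 ends cis to C5 and the C20 methyl cis to C1.

Step 8
Reactants: 12 methyl (1S,3E,4R)-3-[(5E)-7-{[tert-butyl(diphenyl)silyl]oxy}-5-methylhept-5-en-2-ylidene]-1-methyl-2-methylidene-4-[(triethylsilyl)oxy]cyclohexane-1-carboxylate; 2 acrolein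
Product: 13 methyl (1S,4R,5S,6R)-5-[(3E)-5-{[tert-butyl(diphenyl)silyl]oxy}-3-methylpent-3-en-1-yl]-6-formyl-1,5-dimethyl-4-[(triethylsilyl)oxy]-1,2,3,4,5,6,7,8-octahydronaphthalene-1-carboxylate
Conditions: acrolein (5 equiv), Me2AlCl (20 mol %), CH2Cl2, −78 to −40 °C
Reagents that add atoms: none
Why: Me2AlCl-bound acrolein should add to the s-cis locked diene C6=C5–C10=C9 in a concerted, asynchronous, normal-demand [4+2] cycloaddition in which C6–C7 bonding leads and C8–C9 follows, leaving the alkene at C5=C10. The closest known reaction type is the Lewis-acid-catalysed Diels–Alder reaction of 1,2-dialkylidenecyclohexanes with enals. Ring B closes in the six-membered cycloaddition mode, suprafacial on both partners, onto the C5–C10 edge of ring A. C9 is controlled by the alkene geometry fixed in step 7 (C20 outside, C11 inside) together with the face of attack, and C8 by the endo orientation of the complexed formyl group, which places C17 cis to C20. The face is set by the C1 triethylsilyloxy group, held pseudoaxial on the β face by A(1,3) strain with the C20 methyl, so that acrolein should add from the α face. The step needs ortho regioselectivity, endo selectivity and α-face selectivity; these are secured by the larger HOMO coefficient at the unsubstituted C6 terminus (tertiary allyl cation character at C9), by Lewis acid catalysis and by the C1 substituent.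

Step 9
Reactants: 13 methyl (1S,4R,5S,6R)-5-[(3E)-5-{[tert-butyl(diphenyl)silyl]oxy}-3-methylpent-3-en-1-yl]-6-formyl-1,5-dimethyl-4-[(triethylsilyl)oxy]-1,2,3,4,5,6,7,8-octahydronaphthalene-1-carboxylate
Product: 15 methyl (1S,4R,5S,6R)-5-[(3E)-5-{[tert-butyl(diphenyl)silyl]oxy}-3-methylpent-3-en-1-yl]-1,5,6-trimethyl-4-[(triethylsilyl)oxy]-1,2,3,4,5,6,7,8-octahydronaphthalene-1-carboxylate, via tosylhydrazone 14 (not isolated)
Conditions: TsNHNH2 (1.1 equiv), THF, 23 °C; then catecholborane (3 equiv), CHCl3, 0 °C; then NaOAc·3H2O, 60 °C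
Reagents that add atoms: none
Why: Reduction of an aldehyde tosylhydrazone to a methyl group (hydride addition to C=N, loss of sulfinate, loss of N2 from the diazene), which is mild enough for the ester, both silyl ethers and the alkenes and should leave C8 unepimerised because no acid or strong base is present.

Step 10
Reactants: 15 methyl (1S,4R,5S,6R)-5-[(3E)-5-{[tert-butyl(diphenyl)silyl]oxy}-3-methylpent-3-en-1-yl]-1,5,6-trimethyl-4-[(triethylsilyl)oxy]-1,2,3,4,5,6,7,8-octahydronaphthalene-1-carboxylate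
Product: 16 methyl (1S,4R,5S,6R)-5-[(3E)-5-{[tert-butyl(diphenyl)silyl]oxy}-3-methylpent-3-en-1-yl]-4-hydroxy-1,5,6-trimethyl-1,2,3,4,5,6,7,8-octahydronaphthalene-1-carboxylate
Conditions: pyridinium p-toluenesulfonate (20 mol %), MeOH/CH2Cl2, 0 to 23 °C
Reagents that add atoms: none
Why: Acid-catalysed methanolysis of a silyl ether, which should remove the triethylsilyl group much faster than the primary tert-butyldiphenylsilyl group and free only the C1 hydroxyl.

Step 11
Reactants: 16 methyl (1S,4R,5S,6R)-5-[(3E)-5-{[tert-butyl(diphenyl)silyl]oxy}-3-methylpent-3-en-1-yl]-4-hydroxy-1,5,6-trimethyl-1,2,3,4,5,6,7,8-octahydronaphthalene-1-carboxylate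
Product: 19 methyl (1S,5S,6R,8aR)-5-[(3E)-5-{[tert-butyl(diphenyl)silyl]oxy}-3-methylpent-3-en-1-yl]-1,5,6-trimethyl-1,2,3,5,6,7,8,8a-octahydronaphthalene-1-carboxylate, via N-allyl sulfonylhydrazine 17 (not isolated), via allylic diazene 18 (not isolated)
Conditions: 2-nitrobenzenesulfonylhydrazide (2 equiv), PPh3 (2 equiv), diethyl azodicarboxylate (2 equiv), THF, −30 °C; then 23 °C
Reagents that add atoms: none
Why: Reductive 1,3-transposition of an allylic alcohol: Mitsunobu displacement at C1 with inversion puts nitrogen on the α face, loss of 2-nitrobenzenesulfinic acid gives the monoalkyl diazene, and its retro-ene loss of N2 delivers hydrogen suprafacially to the α face of C5 while the alkene moves to C1=C10, so C5 (R) follows from C1 (R).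

Step 12
Reactants: 19 methyl (1S,5S,6R,8aR)-5-[(3E)-5-{[tert-butyl(diphenyl)silyl]oxy}-3-methylpent-3-en-1-yl]-1,5,6-trimethyl-1,2,3,5,6,7,8,8a-octahydronaphthalene-1-carboxylate
Product: 20 methyl (1S,5S,6R,8aR)-5-[(3E)-5-hydroxy-3-methylpent-3-en-1-yl]-1,5,6-trimethyl-1,2,3,5,6,7,8,8a-octahydronaphthalene-1-carboxylate
Conditions: Bu4NF, THF, 0 to 23 °C
Reagents that add atoms: none
Why: Fluoride-induced cleavage of the silyl ether frees the C15 alcohol without touching the hindered C4 ester or either alkene.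

Step 13
Reactants: 20 methyl (1S,5S,6R,8aR)-5-[(3E)-5-hydroxy-3-methylpent-3-en-1-yl]-1,5,6-trimethyl-1,2,3,5,6,7,8,8a-octahydronaphthalene-1-carboxylate
Product: 21 methyl (1S,5S,6R,8aR)-5-[(3E)-5-(formyloxy)-3-methylpent-3-en-1-yl]-1,5,6-trimethyl-1,2,3,5,6,7,8,8a-octahydronaphthalene-1-carboxylate (CNP0188193.1)
Conditions: acetic formic anhydride (from Ac2O and HCO2H), pyridine, CH2Cl2, 0 °C
Reagents that add atoms: acetic formic anhydride, CC(=O)OC=O
Why: O-Formylation of the primary allylic alcohol by the mixed anhydride, which transfers the more electrophilic formyl group and touches no stereocentre.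

**Compound list**

1 | methyl 2-methyl-3-oxobutanoate | CC(=O)C(C)C(=O)OC | starting material
2 | acrolein | C=CC=O | starting material
3 | methyl (2S)-2-acetyl-2-methyl-5-oxopentanoate | COC(=O)[C@@](C(C)=O)(C)CCC=O | intermediate
4 | propyne | CC#C | starting material
5 | methyl (2S,5R)-2-acetyl-5-hydroxy-2-methyloct-6-ynoate | COC(=O)[C@@](C(C)=O)(C)CC[C@@H](O)C#CC | intermediate
6 | methyl (2S,5R)-2-acetyl-2-methyl-5-[(triethylsilyl)oxy]oct-6-ynoate | COC(=O)[C@@](C(C)=O)(C)CC[C@@H](O[Si](CC)(CC)CC)C#CC | intermediate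
7 | methyl (2S,5R)-2-methyl-5-[(triethylsilyl)oxy]-2-{1-[(trifluoromethanesulfonyl)oxy]ethenyl}oct-6-ynoate | COC(=O)[C@@](C(=C)OS(=O)(=O)C(F)(F)F)(C)CC[C@@H](O[Si](CC)(CC)CC)C#CC | intermediate
8 | (2E)-3-methylpent-2-en-4-yn-1-ol | C#C/C(C)=C/CO | starting material
9 | tert-butyl{[(2E)-3-methylpent-2-en-4-yn-1-yl]oxy}diphenylsilane | C#C/C(C)=C/CO[Si](c1ccccc1)(c1ccccc1)C(C)(C)C | intermediate
10 | tert-butyl{[(2E)-3-methylpenta-2,4-dien-1-yl]oxy}diphenylsilane | C=C/C(C)=C/CO[Si](c1ccccc1)(c1ccccc1)C(C)(C)C | intermediate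
11 | 9-[(3E)-5-{[tert-butyl(diphenyl)silyl]oxy}-3-methylpent-3-en-1-yl]-9-borabicyclo[3.3.1]nonane | C(C/C(C)=C/CO[Si](c1ccccc1)(c1ccccc1)C(C)(C)C)B1C2CCCC1CCC2 | intermediate
12 | methyl (1S,3E,4R)-3-[(5E)-7-{[tert-butyl(diphenyl)silyl]oxy}-5-methylhept-5-en-2-ylidene]-1-methyl-2-methylidene-4-[(triethylsilyl)oxy]cyclohexane-1-carboxylate | COC(=O)[C@@]1(C)CC[C@@H](O[Si](CC)(CC)CC)/C(=C(\C)CC/C(C)=C/CO[Si](c2ccccc2)(c2ccccc2)C(C)(C)C)C1=C | intermediate
13 | methyl (1S,4R,5S,6R)-5-[(3E)-5-{[tert-butyl(diphenyl)silyl]oxy}-3-methylpent-3-en-1-yl]-6-formyl-1,5-dimethyl-4-[(triethylsilyl)oxy]-1,2,3,4,5,6,7,8-octahydronaphthalene-1-carboxylate | COC(=O)[C@@]1(C)CC[C@@H](O[Si](CC)(CC)CC)C2=C1CC[C@@H](C=O)[C@]2(C)CC/C(C)=C/CO[Si](c3ccccc3)(c3ccccc3)C(C)(C)C | intermediate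
14 | N'-tosylhydrazone of aldehyde 13 (E at C=N) | COC(=O)[C@@]1(C)CC[C@@H](O[Si](CC)(CC)CC)C2=C1CC[C@@H](/C=N/NS(=O)(=O)c3ccc(C)cc3)[C@]2(C)CC/C(C)=C/CO[Si](c3ccccc3)(c3ccccc3)C(C)(C)C | intermediate
15 | methyl (1S,4R,5S,6R)-5-[(3E)-5-{[tert-butyl(diphenyl)silyl]oxy}-3-methylpent-3-en-1-yl]-1,5,6-trimethyl-4-[(triethylsilyl)oxy]-1,2,3,4,5,6,7,8-octahydronaphthalene-1-carboxylate | COC(=O)[C@@]1(C)CC[C@@H](O[Si](CC)(CC)CC)C2=C1CC[C@@H](C)[C@]2(C)CC/C(C)=C/CO[Si](c3ccccc3)(c3ccccc3)C(C)(C)C | intermediate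
16 | methyl (1S,4R,5S,6R)-5-[(3E)-5-{[tert-butyl(diphenyl)silyl]oxy}-3-methylpent-3-en-1-yl]-4-hydroxy-1,5,6-trimethyl-1,2,3,4,5,6,7,8-octahydronaphthalene-1-carboxylate | COC(=O)[C@@]1(C)CC[C@@H](O)C2=C1CC[C@@H](C)[C@]2(C)CC/C(C)=C/CO[Si](c3ccccc3)(c3ccccc3)C(C)(C)C | intermediate
17 | methyl (1S,4S,5S,6R)-5-[(3E)-5-{[tert-butyl(diphenyl)silyl]oxy}-3-methylpent-3-en-1-yl]-1,5,6-trimethyl-4-[1-(2-nitrobenzenesulfonyl)hydrazinyl]-1,2,3,4,5,6,7,8-octahydronaphthalene-1-carboxylate | COC(=O)[C@@]1(C)CC[C@H](N(N)S(=O)(=O)c3ccccc3[N+](=O)[O-])C2=C1CC[C@@H](C)[C@]2(C)CC/C(C)=C/CO[Si](c3ccccc3)(c3ccccc3)C(C)(C)C | intermediate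
18 | methyl (1S,4S,5S,6R)-5-[(3E)-5-{[tert-butyl(diphenyl)silyl]oxy}-3-methylpent-3-en-1-yl]-4-diazenyl-1,5,6-trimethyl-1,2,3,4,5,6,7,8-octahydronaphthalene-1-carboxylate | COC(=O)[C@@]1(C)CC[C@H](N=N)C2=C1CC[C@@H](C)[C@]2(C)CC/C(C)=C/CO[Si](c3ccccc3)(c3ccccc3)C(C)(C)C | intermediate
19 | methyl (1S,5S,6R,8aR)-5-[(3E)-5-{[tert-butyl(diphenyl)silyl]oxy}-3-methylpent-3-en-1-yl]-1,5,6-trimethyl-1,2,3,5,6,7,8,8a-octahydronaphthalene-1-carboxylate | COC(=O)[C@@]1(C)CCC=C2[C@H]1CC[C@@H](C)[C@]2(C)CC/C(C)=C/CO[Si](c3ccccc3)(c3ccccc3)C(C)(C)C | intermediate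
20 | methyl (1S,5S,6R,8aR)-5-[(3E)-5-hydroxy-3-methylpent-3-en-1-yl]-1,5,6-trimethyl-1,2,3,5,6,7,8,8a-octahydronaphthalene-1-carboxylate | COC(=O)[C@@]1(C)CCC=C2[C@H]1CC[C@@H](C)[C@]2(C)CC/C(C)=C/CO | intermediate
21 | methyl (1S,5S,6R,8aR)-5-[(3E)-5-(formyloxy)-3-methylpent-3-en-1-yl]-1,5,6-trimethyl-1,2,3,5,6,7,8,8a-octahydronaphthalene-1-carboxylate | COC(=O)[C@@]1(C)CCC=C2[C@H]1CC[C@@H](C)[C@]2(C)CC/C(C)=C/COC=O | target

**Summary**

Total steps: 13. Longest linear sequence: 11 steps (steps 1–4 and 7–13).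

Steps most likely to fail:

Risk 1 (step 8, cycloaddition). Bond formation at the fully substituted C9 terminus may be slow. Face selectivity may erode, because in one ring-A conformer the axial C4 methyl shields the α face at C6 and works against the C1 silyloxy group. Endo selectivity may drop, and the Lewis acid may ionise the allylic silyl ether. The fallback adds reagent control. Diene 12 is treated with the known dienophile (4S)-3-acryloyl-4-benzyl-1,3-oxazolidin-2-one and Et2AlCl (1.4 equiv, CH2Cl2, −78 °C). The aluminium-chelated s-cis imide exposes its Cα Si face, which is the face that endo attack on the α side of the diene requires, and should give the N-acyl oxazolidinone adduct F1. LiBH4 with one equivalent of MeOH (Et2O, 0 °C) removes the auxiliary and gives the primary alcohol F2, with the hindered C4 ester expected to survive. Oxidation with Dess–Martin periodinane returns the route at aldehyde 13.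

Risk 2 (step 7, cascade). The alkylborane may couple with the vinyl triflate before the 6-exo-dig insertion, or the dienylpalladium may lose its geometry while the slow B-alkyl transmetalation is awaited. The fallback separates ring closure from chain attachment. Triflate 7 is cyclised with (Me3Sn)2, Pd(PPh3)4 and LiCl (THF, 60 °C; carbopalladation then stannylation) to the dienyl stannane F3. Iodine (CH2Cl2, 0 °C) exchanges tin for iodine with retention and gives the dienyl iodide F4. F4 is then coupled with borane 11 in a separate B-alkyl Suzuki–Miyaura reaction (PdCl2(dppf), AsPh3, Cs2CO3, DMF/THF/H2O, 23 °C), which returns the route at diene 12.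

Risk 3 (step 11, transposition). The Mitsunobu displacement at the hindered C1 carbinol, flanked by the tetrasubstituted alkene and the quaternary C9, may stall or give elimination. The fallback replaces the sigmatropic hydrogen transfer by palladium hydride delivery. Alcohol 16 is formylated (acetic formic anhydride, pyridine) to the allylic formate F5. Pd(OAc)2 (5 mol %) with PBu3 (20 mol %) in dioxane at 80 °C should ionise F5 anti to the formate, lose CO2 and deliver hydride from the α face to the more substituted C5 terminus. This returns the route at 19.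

Further compounds
F1 | step 8 | methyl (1S,4R,5S,6R)-6-{[(4S)-4-benzyl-2-oxo-1,3-oxazolidin-3-yl]carbonyl}-5-[(3E)-5-{[tert-butyl(diphenyl)silyl]oxy}-3-methylpent-3-en-1-yl]-1,5-dimethyl-4-[(triethylsilyl)oxy]-1,2,3,4,5,6,7,8-octahydronaphthalene-1-carboxylate | COC(=O)[C@@]1(C)CC[C@@H](O[Si](CC)(CC)CC)C2=C1CC[C@@H](C(=O)N3[C@@H](Cc4ccccc4)COC3=O)[C@]2(C)CC/C(C)=C/CO[Si](c5ccccc5)(c5ccccc5)C(C)(C)C
F2 | step 8 | methyl (1S,4R,5S,6R)-5-[(3E)-5-{[tert-butyl(diphenyl)silyl]oxy}-3-methylpent-3-en-1-yl]-6-(hydroxymethyl)-1,5-dimethyl-4-[(triethylsilyl)oxy]-1,2,3,4,5,6,7,8-octahydronaphthalene-1-carboxylate | COC(=O)[C@@]1(C)CC[C@@H](O[Si](CC)(CC)CC)C2=C1CC[C@@H](CO)[C@]2(C)CC/C(C)=C/CO[Si](c3ccccc3)(c3ccccc3)C(C)(C)C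
F3 | step 7 | methyl (1S,3E,4R)-1-methyl-2-methylidene-4-[(triethylsilyl)oxy]-3-[1-(trimethylstannyl)ethylidene]cyclohexane-1-carboxylate | COC(=O)[C@@]1(C)CC[C@@H](O[Si](CC)(CC)CC)/C(=C(\C)[Sn](C)(C)C)C1=C
F4 | step 7 | methyl (1S,3E,4R)-3-(1-iodoethylidene)-1-methyl-2-methylidene-4-[(triethylsilyl)oxy]cyclohexane-1-carboxylate | COC(=O)[C@@]1(C)CC[C@@H](O[Si](CC)(CC)CC)/C(=C(\C)I)C1=C
F5 | step 11 | methyl (1S,4R,5S,6R)-5-[(3E)-5-{[tert-butyl(diphenyl)silyl]oxy}-3-methylpent-3-en-1-yl]-4-(formyloxy)-1,5,6-trimethyl-1,2,3,4,5,6,7,8-octahydronaphthalene-1-carboxylate | COC(=O)[C@@]1(C)CC[C@@H](OC=O)C2=C1CC[C@@H](C)[C@]2(C)CC/C(C)=C/CO[Si](c3ccccc3)(c3ccccc3)C(C)(C)C
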